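**The crossing.** J, made from G on L, is also used up by G to give Q, so it has a level at which making and using come level. Each step counts G once, so that crossing is a fixed ratio of J to L however much G remains, and L follows E/Z, fresh over spent salt.

| setting | Wednesday's | Saturday's | flask |
|---|---|---|---|
| G | 0.022 M | 0.022 M | 0.022 M |
| E | 0.016 M | 0.036 M | 0.0242 M |
| D | 2.2 mM | 2.2 mM | 2.2 mM |
| remark | run made earlier | run made earlier |  |
| time |  |  | 15 d |
| volume of the second phase over the first |  |  | 2.0 |

| run | time / d | G / % | J / % |
|---|---|---|---|
| Wednesday's | 1.25 | 4.4 | 3.5 |
| Wednesday's | 3.00 | 1.1 | 1.4 |
| Wednesday's | 8.00 | 1.3 | 3.2 |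
| Wednesday's | 20.0 | 0.2 | 2.0 |
| Saturday's | 5.00 | 0.5 | 11.2 |
| Saturday's | 10.0 | 0 | 11.1 |
| Saturday's | 15.0 | 1.2 | 11.4 |
| Saturday's | 20.0 | 0 | 11.3 |

(each reading ± 1 percentage point)

- percent here means G units held: one Q counts as two
- in the second phase: E, Z; everything else is in the first
- charges count per volume of the first phase; a concentration in a rate is the amount of a species over the volume of its own phase; every rate counts per litre of the first phase
- the earlier runs were read with a standard deviation of 1 percentage point
- steps thought possible: D + E <-> L + Z; G + L -> J + D; G + J -> Q
- the earlier runs hold the two phases in the same ratio of volumes as the flask asked about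
- the reaction counts as stopped when no species that holds the G changes by six tenths of a point or more over the second half of the time

- why nothing more happens at 15 d, or that something still does (all of G has reacted / it is still moving / no working catalyst is left / E has run out first / forward and back rates have come level)
- how much of the G has reacted by 15 d
- how much J there is at 15 d, in percent of the G charged

**First reading.** We take Saturday's flat J, 11.3%, as the crossing. Each J ever made spent one E, and each Q holds one such J plus a further G, so that run's finished turnovers spent E equal to 55.6% of its G charge, which counts its E/Z as 1.94. Standing L holds a further spent E, at most 10.0% of the G charge, and this count leaves that out, so its E/Z reads high. This gives the crossing share, the final J as a fraction of the G charge per unit of E/Z so counted, at this charge of G and D: 5.82%.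

**First objection.** One run makes no straight line. Wednesday's J from 3.00 d on averages 2.20%, so its finished turnovers spent 51.1% and its counted E/Z is 0.423. The share then predicts 2.46%, and single readings scatter by 1 percentage point, so the line stands.

**Our flask.** Taking the finished turnovers as 52.9% of the G charge, the flask has a counted E/Z of 1.08, with J at 6.28%. That count leaves 51.9% of its E, less what stands in L, so G is the limiting reagent.

**Second objection.** G might give out before J reaches the crossing. But the crossing is a small part of the charge, and Wednesday's G already read 1.1% at 3.00 d with less E than this flask.

**The forecast.** It gives all of G has reacted, 99.9% reacted and J at 6.2%, a little below our figure, holding that “J at the end sits near the balance between making and consuming it”.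

**The result.** The flask gives all of G has reacted, 100% reacted and J at 6.92%. Read on the E the flask has left, 50%, rather than on the turnover count, the crossing share gives 5.82%.

    D + E ⇌ L + Z (K = 0.180, k = 1700 M⁻¹ h⁻¹)
    G + L → J + D (k = 160 M⁻¹ h⁻¹)
    G + J → Q (k = 43.0 M⁻¹ h⁻¹)

**Less G.** The neighbour holds G at 0.0055 M, a quarter of the flask's, with E and D unchanged. It keeps 80% of its E, so E/Z stands at 3.92. Rescaled to this smaller G charge, the crossing share puts the level at 91.3% of the charge. At 15.0 d its G reads 0%, L 41.4%, and J stands lower than that level, at 45.7%.

Readings and results are calculated on assumed constants; scatter was added.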